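**Retrosynthetic overview**
- The strategy rests on the C5–C5a bond of the 2,5-dihydro-1-benzoxepine (O1, C2, C3-Me, C4, C5, C5a, C9a; ring B). This bond joins the CH2 terminus of a prenyl-type five-carbon unit, already held through C2 on O1, to the phloroglucinol carbon ortho to O1 (ring A). Cutting it opens ring B to an O-tethered tertiary allylic alcohol.
- O1–C2 is then cut to the para phenol of a dihydrochalcone and the CH2 of a vinyl epoxide; the aryl–C(=O) bond at C7 is cut to phloroglucinol and a dihydrocinnamic acid.
- Forward: phloroglucinol 1 + acid 2 → 3-hydroxyphloretin 3; 3 + 2-methyl-2-vinyloxirane 4 → tethered ether 5; 5 → target 6.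
- Ring order: ring A and the catechol ring C are bought; the seven-membered ring B is the only ring made and closes last.

Key step: step 3

Remark: the target has no stereocentre and its only alkene is ring-constrained cis, so racemic 4 is used and the carbinol centre of 5, which step 3 erases, is left undefined.

Step 1
Reactants: 1 phloroglucinol (1.5 equiv); 2 3-(3,4-dihydroxyphenyl)propanoic acid
Product: 3 3-hydroxyphloretin, i.e. 3-(3,4-dihydroxyphenyl)-1-(2,4,6-trihydroxyphenyl)propan-1-one
Conditions: BF3·OEt2 (as solvent and promoter), 80 °C, Ar; then aq. NaOAc
Reagents that add atoms: none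
Why: Friedel–Crafts C-acylation of the symmetric, highly nucleophilic phloroglucinol by the BF3-activated acid (the standard entry to 2,4,6-trihydroxyaryl ketones) can give only one mono-acyl isomer, the first acyl group should deactivate the ring against a second, and the catechol ring is a far poorer nucleophile.

Step 2
Reactants: 3 3-hydroxyphloretin; 4 2-methyl-2-vinyloxirane (racemic, 1.5 equiv)
Product: 5 3-hydroxyphloretin 4'-O-(2-hydroxy-2-methylbut-3-enyl) ether, i.e. 3-(3,4-dihydroxyphenyl)-1-[2,6-dihydroxy-4-(2-hydroxy-2-methylbut-3-enyloxy)phenyl]propan-1-one (racemic)
Conditions: K2CO3 (0.3 equiv), DMF, 60 °C, sealed vessel, Ar; dilute HCl work-up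
Reagents that add atoms: none
Why: SN2 opening of the 2,2-disubstituted epoxide at its unhindered CH2 by the phenoxide para to the acyl group, which is roughly two pKa units more acidic than the catechol and the chelated ortho hydroxyls and so should be the only one appreciably ionised by substoichiometric carbonate (the alkoxide formed passes the base on to the next molecule of 3); the quaternary carbinol carbon comes untouched from racemic 4.

Step 3
Reactants: 5 3-hydroxyphloretin 4'-O-(2-hydroxy-2-methylbut-3-enyl) ether
Product: 6 3-(3,4-dihydroxyphenyl)-1-(6,8-dihydroxy-3-methyl-2,5-dihydro-1-benzoxepin-7-yl)propan-1-one (target)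
Conditions: BF3·OEt2 (1 equiv, promoter), dry 1,4-dioxane, 0.005 M, rt, Ar; quench with aq. NaHCO3 as soon as 5 is consumed
Reagents that add atoms: none
Why: BF3·OEt2 should ionise the tertiary allylic C–OH of 5 to an O1-tethered allyl cation delocalised over C3 and C5, and the ring A carbon ortho to the ether oxygen (future C5a) should attack the unsubstituted C5 terminus in a Friedel–Crafts allylation, proton loss then restoring the arene. The closest known reactions are the BF3·OEt2-mediated C-prenylation of acylphloroglucinols with 2-methylbut-3-en-2-ol, which forms the same aryl–CH2 bond at the primary allyl terminus, and Lewis-acid intramolecular Friedel–Crafts allylations by allylic alcohols. Ring B closes in a seven-membered endo mode with C3=C4 inside the ring, which the ring size forces to be cis; rotation about C3–C4 in the tertiary-centred cation is easy, so the reactive geometry should be reachable. No stereocentre is formed and the racemic carbinol centre of 5 is erased. The step needs attack at the CH2 terminus (seven- over five-membered closure) at a single arene position: the first should follow from the steric shielding of the tertiary terminus, the strained alignment of a five-ring closure through the three-atom O–CH2–C tether and the reversibility of tert-alkylation on phloroglucinols, while the second is fixed because the two carbons ortho to O1 are equivalent by symmetry and three oxygen donors keep them nucleophilic despite the acyl group. High dilution should suppress intermolecular allylation, and the early bicarbonate quench should limit acid-induced addition of the C6 hydroxyl across C3=C4 and ionisation of the new allylic aryl ether.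

**Compound list**
1 | phloroglucinol | Oc1cc(O)cc(O)c1 | starting material
2 | 3-(3,4-dihydroxyphenyl)propanoic acid | OC(=O)CCc1ccc(O)c(O)c1 | starting material
3 | 3-hydroxyphloretin | O=C(CCc1ccc(O)c(O)c1)c1c(O)cc(O)cc1O | intermediate
4 | 2-methyl-2-vinyloxirane (racemic) | CC1(C=C)CO1 | starting material
5 | 3-hydroxyphloretin 4'-O-(2-hydroxy-2-methylbut-3-enyl) ether (racemic) | CC(O)(C=C)COc1cc(O)c(C(=O)CCc2ccc(O)c(O)c2)c(O)c1 | intermediate
6 | 3-(3,4-dihydroxyphenyl)-1-(6,8-dihydroxy-3-methyl-2,5-dihydro-1-benzoxepin-7-yl)propan-1-one | CC1=CCc2c(cc(O)c(C(=O)CCc3ccc(O)c(O)c3)c2O)OC1 | target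

Total step count: 3. Longest linear sequence: 3 steps (1 or 2 to 6).

**Steps most likely to fail**

1. Step 3 (ring closure). The tethered allyl cation may be captured at its tertiary terminus (five-membered closure), lose a proton to a diene, or alkylate a second molecule. The product may also react on under acid, by addition of the C6 hydroxyl across C3=C4 or by ionisation of its allylic aryl ether. Fallback (ring-closing metathesis, making C3=C4 instead of C5–C5a), setting out from 3: allyl bromide and K2CO3 in acetone should etherify the para hydroxyl to give 4'-O-allyl-3-hydroxyphloretin F1. Heating F1 in N,N-diethylaniline at about 190 °C should effect the aromatic Claisen rearrangement to 3'-C-allyl-3-hydroxyphloretin F2 (the two ortho carbons are equivalent). 3-Chloro-2-methylprop-1-ene and K2CO3 in acetone should then re-etherify the regenerated para hydroxyl to give 3'-C-allyl-4'-O-(2-methylallyl)-3-hydroxyphloretin F3. Second-generation Grubbs catalyst in CH2Cl2 at 40 °C should close F3 with loss of ethene, a closure type established for 3-methyl-2,5-dihydro-1-benzoxepines, and the fallback comes back to the route at 6.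

2. Step 2 (tether attachment). Site selectivity among the five phenolic hydroxyls may be lost (alkylation of the catechol or of a second ring A hydroxyl), the weakly nucleophilic phenoxide may open the epoxide only slowly, and the catechol may be oxidised by air under base. Fallback (catechol masked before the tether is attached), setting out from 3: dichlorodiphenylmethane in diphenyl ether at about 175 °C should convert only the ortho-dihydroxy unit into 3-hydroxyphloretin 3,4-O-diphenylmethylene ketal F4. F4 and 4 under the conditions of step 2, now with a single unchelated hydroxyl, should give the ketal-protected tethered ether F5. BF3·OEt2 in dilute dioxane as in step 3 should close F5 to the ketal-protected benzoxepine F6. Aqueous acetic acid (4:1, about 70 °C) should hydrolyse the ketal with release of benzophenone, and the fallback comes back to the route at 6.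

3. Step 1 (acylation). O-Acylation may fail to go on to the C-acyl compound, a second acylation or self-acylation of the acid on its catechol ring may compete, and the product may be held back as boron chelates. Fallback (Hoesch reaction, a nitrile in place of the acid), setting out from 1: 3-(3,4-dihydroxyphenyl)propanenitrile F7 (a bought-in building block), ZnCl2 and dry HCl in Et2O at 0 °C should give 3-(3,4-dihydroxyphenyl)-1-(2,4,6-trihydroxyphenyl)propan-1-iminium chloride F8. Hot water should hydrolyse F8 with loss of ammonium chloride, and the fallback comes back to the route at 3.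

**Further compounds**
F1 | step 3 | 4'-O-allyl-3-hydroxyphloretin | C=CCOc1cc(O)c(C(=O)CCc2ccc(O)c(O)c2)c(O)c1
F2 | step 3 | 3'-C-allyl-3-hydroxyphloretin | C=CCc1c(O)cc(O)c(C(=O)CCc2ccc(O)c(O)c2)c1O
F3 | step 3 | 3'-C-allyl-4'-O-(2-methylallyl)-3-hydroxyphloretin | C=CCc1c(OCC(C)=C)cc(O)c(C(=O)CCc2ccc(O)c(O)c2)c1O
F4 | step 2 | 3-hydroxyphloretin 3,4-O-diphenylmethylene ketal | O=C(CCc1ccc2OC(c3ccccc3)(c3ccccc3)Oc2c1)c1c(O)cc(O)cc1O
F5 | step 2 | 3,4-O-diphenylmethylene ketal of 5 (racemic) | CC(O)(C=C)COc1cc(O)c(C(=O)CCc2ccc3OC(c4ccccc4)(c4ccccc4)Oc3c2)c(O)c1
F6 | step 2 | 3,4-O-diphenylmethylene ketal of 6 | CC1=CCc2c(cc(O)c(C(=O)CCc3ccc4OC(c5ccccc5)(c5ccccc5)Oc4c3)c2O)OC1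
F7 | step 1 | 3-(3,4-dihydroxyphenyl)propanenitrile | N#CCCc1ccc(O)c(O)c1
F8 | step 1 | 3-(3,4-dihydroxyphenyl)-1-(2,4,6-trihydroxyphenyl)propan-1-iminium chloride | [NH2+]=C(CCc1ccc(O)c(O)c1)c1c(O)cc(O)cc1O.[Cl-]
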